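The tetralone is cut at both bonds that join the hydroquinone ring to its four-carbon bridge: C4–C4a and C1–C8a. The 5,8-dihydroxybenzo ring (C4a–C8a) is read as a masked p-benzoquinone, whose C4a=C8a double bond serves as dienophile, and C1–C4 as a (1E,3E)-diene bearing the naphthyl group on C4 and a silyloxy group on C1. A catalytic enantioselective Diels–Alder reaction closes the six-membered ring and sets the C4 stereocentre in one operation; enolisation and acylation in the same flask restore the aromatic ring. Saturation of the ring alkene, oxidation at C1 and deprotection finish the synthesis. The diene comes from 5-methoxy-1-naphthol in four steps.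

Key step: step 5

Assumption: the sense of induction in step 5 is taken from the accepted pre-transition-state model of prolinol-derived oxazaborolidinium catalysts (quinone bound as an s-trans enone, endo attack on the face remote from the gem-diphenyl unit, silyloxy-bearing diene terminus bonding next to the complexed carbonyl), which points to the (S)-prolinol-derived catalyst for the (S)-configured target; should the adduct prove antipodal, the (R)-catalyst is used and nothing else changes.

Step 1
Reactants: 1 5-methoxynaphthalen-1-ol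
Product: 3 4-bromo-5-methoxynaphthalen-1-yl pivalate, via 4-bromo-5-methoxynaphthalen-1-ol 2 (not isolated)
Conditions: NBS (1.0 equiv), MeCN, −30 → 0 °C; then Et3N, DMAP (cat.), PivCl, 0 °C → rt
Reagents that add atoms: N-bromosuccinimide O=C1CCC(=O)N1Br; pivaloyl chloride CC(C)(C)C(=O)Cl
Why: Electrophilic aromatic bromination of a free 1-naphthol should go para to the hydroxyl group (C4, an α-position that tolerates the peri methoxy group as in 1,5-dimethoxynaphthalene), and esterification in the same flask protects the oxidation-prone bromonaphthol.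

Step 2
Reactants: 3 4-bromo-5-methoxynaphthalen-1-yl pivalate; 4 allyltributylstannane
Product: 5 4-allyl-5-methoxynaphthalen-1-yl pivalate
Conditions: Pd(PPh3)4 (5 mol %), toluene, 105 °C
Reagents that add atoms: none
Why: Stille coupling (oxidative addition of the aryl bromide, allyl transfer from tin, reductive elimination) tolerates the aryl ester and the methyl ether.

Step 3
Reactants: 5 4-allyl-5-methoxynaphthalen-1-yl pivalate; 6 (E)-but-2-enal
Product: 7 5-methoxy-4-[(E)-4-oxobut-2-en-1-yl]naphthalen-1-yl pivalate
Conditions: Hoveyda–Grubbs second-generation catalyst (3 mol %), crotonaldehyde (5 equiv), CH2Cl2, 40 °C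
Reagents that add atoms: none
Why: Olefin cross-metathesis of a terminal allyl arene with crotonaldehyde should give the (E)-enal under thermodynamic control, driven by loss of volatile propene.

Step 4
Reactants: 7 5-methoxy-4-[(E)-4-oxobut-2-en-1-yl]naphthalen-1-yl pivalate
Product: 8 4-[(1E,3E)-4-(tert-butyldimethylsilyloxy)buta-1,3-dien-1-yl]-5-methoxynaphthalen-1-yl pivalate
Conditions: TBSOTf (1.2 equiv), Et3N (2 equiv), Et2O, 0 °C → rt
Reagents that add atoms: tert-butyldimethylsilyl triflate CC(C)(C)[Si](C)(C)OS(=O)(=O)C(F)(F)F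
Why: O-silylation of the enal followed by γ-deprotonation (vinylogous soft enolisation) gives the silyl dienol ether, the s-trans enal conformer leading to the 1E enol ether and allylic strain placing the aryl group trans at the new C3=C4 bond.

Step 5
Reactants: 8 4-[(1E,3E)-4-(tert-butyldimethylsilyloxy)buta-1,3-dien-1-yl]-5-methoxynaphthalen-1-yl pivalate; 9 1,4-benzoquinone
Product: 11 (5S,8S)-8-(tert-butyldimethylsilyloxy)-5-[8-methoxy-4-(pivaloyloxy)naphthalen-1-yl]-5,8-dihydronaphthalene-1,4-diyl dipivalate, via endo Diels–Alder adduct 10 (not isolated)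
Conditions: 8 (1.1 equiv), 9 (1.0 equiv), oxazaborolidinium triflimide from (S)-α,α-diphenylprolinol, o-tolylboroxine and Tf2NH (20 mol %), CH2Cl2, −78 °C; then Et3N, DMAP, PivCl, −78 → 0 °C
Reagents that add atoms: pivaloyl chloride CC(C)(C)C(=O)Cl
Why: The chiral boron cation binds one quinone carbonyl and lowers the LUMO of the adjacent C=C, which adds the diene in a concerted, asynchronous, endo [4+2] cycloaddition (the known oxazaborolidinium-catalysed Diels–Alder reaction of quinones with silyloxy dienes), forming C4–C4a and C1–C8a of the tetralone at once. Et3N/DMAP/PivCl then removes both ring-fusion protons by enolisation and traps the hydroquinone as its dipivalate before it can lose silanol or be oxidised. The only ring closed, the cyclohexene, forms by intermolecular suprafacial [4+2] addition across the quinone C=C. The aryl-bearing stereocentre is set by the catalyst, whose gem-diphenyl unit blocks one face of the bound s-trans enone, together with the endo approach; the (1E,3E) geometry makes silyloxy and aryl groups cis, and the two ring-fusion centres are erased on aromatisation. Three selectivities are needed, because exo attack or the reversed diene orientation would give the antipode after aromatisation: facial (catalyst), endo (secondary overlap with the second carbonyl, reinforced by the Lewis acid) and orientational (the silyloxy donor makes the aryl-bearing terminus the nucleophilic one, so it bonds β to the complexed carbonyl). Regiochemistry does not arise because the quinone is symmetric, and the slight excess of diene leaves no quinone that could oxidise the hydroquinone when base is added.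

Step 6
Reactants: 11 (5S,8S)-8-(tert-butyldimethylsilyloxy)-5-[8-methoxy-4-(pivaloyloxy)naphthalen-1-yl]-5,8-dihydronaphthalene-1,4-diyl dipivalate
Product: 12 (5S,8S)-8-(tert-butyldimethylsilyloxy)-5-[8-methoxy-4-(pivaloyloxy)naphthalen-1-yl]-5,6,7,8-tetrahydronaphthalene-1,4-diyl dipivalate
Conditions: 2-nitrobenzenesulfonohydrazide (excess), Et3N, CH2Cl2, rt
Reagents that add atoms: none
Why: Diimide generated in situ delivers H2 suprafacially to the only non-aromatic alkene without a metal hydride (diimide reduction), so no double-bond migration can scramble the doubly benzylic stereocentre and the benzylic C–O bond is not hydrogenolysed.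

Step 7
Reactants: 12 (5S,8S)-8-(tert-butyldimethylsilyloxy)-5-[8-methoxy-4-(pivaloyloxy)naphthalen-1-yl]-5,6,7,8-tetrahydronaphthalene-1,4-diyl dipivalate
Product: 13 (5S,8S)-8-hydroxy-5-[8-methoxy-4-(pivaloyloxy)naphthalen-1-yl]-5,6,7,8-tetrahydronaphthalene-1,4-diyl dipivalate
Conditions: HF·pyridine, pyridine, THF, 0 °C → rt
Reagents that add atoms: none
Why: Fluoride cleavage of the alkyl silyl ether under buffered acidic conditions should leave the aryl pivalates untouched, since they are too hindered to migrate to the new hydroxyl group and the acylated ring disfavours benzylic ionisation.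

Step 8
Reactants: 13 (5S,8S)-8-hydroxy-5-[8-methoxy-4-(pivaloyloxy)naphthalen-1-yl]-5,6,7,8-tetrahydronaphthalene-1,4-diyl dipivalate
Product: 14 (5S)-5-[8-methoxy-4-(pivaloyloxy)naphthalen-1-yl]-8-oxo-5,6,7,8-tetrahydronaphthalene-1,4-diyl dipivalate
Conditions: Dess–Martin periodinane, CH2Cl2, 0 °C → rt, dark
Reagents that add atoms: none
Why: Dess–Martin oxidation of the secondary benzylic alcohol gives the aryl ketone and removes the auxiliary carbinol stereocentre, while all phenols are masked and the remaining stereocentre is not α to the new carbonyl.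

Step 9
Reactants: 14 (5S)-5-[8-methoxy-4-(pivaloyloxy)naphthalen-1-yl]-8-oxo-5,6,7,8-tetrahydronaphthalene-1,4-diyl dipivalate
Product: 15 (4S)-5,8-dihydroxy-4-(4-hydroxy-8-methoxynaphthalen-1-yl)-3,4-dihydronaphthalen-1(2H)-one
Conditions: LiOH·H2O (10 equiv), degassed THF–H2O, 0 °C → rt, Ar, dark; then 1 M HCl
Reagents that add atoms: none
Why: Saponification of the three aryl esters (acyl–oxygen cleavage with phenoxide leaving groups) under exclusion of oxygen should free the hydroquinone and the naphthol without touching the stereocentre, which is γ to the ketone.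

Compound list
1 | 5-methoxynaphthalen-1-ol | COc1cccc2c(O)cccc12 | starting material
2 | 4-bromo-5-methoxynaphthalen-1-ol | COc1cccc2c(O)ccc(Br)c12 | intermediate
3 | 4-bromo-5-methoxynaphthalen-1-yl pivalate | COc1cccc2c(OC(=O)C(C)(C)C)ccc(Br)c12 | intermediate
4 | allyltributylstannane | C=CC[Sn](CCCC)(CCCC)CCCC | starting material
5 | 4-allyl-5-methoxynaphthalen-1-yl pivalate | COc1cccc2c(OC(=O)C(C)(C)C)ccc(CC=C)c12 | intermediate
6 | (E)-but-2-enal (crotonaldehyde) | C/C=C/C=O | starting material
7 | 5-methoxy-4-[(E)-4-oxobut-2-en-1-yl]naphthalen-1-yl pivalate | COc1cccc2c(OC(=O)C(C)(C)C)ccc(C/C=C/C=O)c12 | intermediate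
8 | 4-[(1E,3E)-4-(tert-butyldimethylsilyloxy)buta-1,3-dien-1-yl]-5-methoxynaphthalen-1-yl pivalate | COc1cccc2c(OC(=O)C(C)(C)C)ccc(/C=C/C=C/O[Si](C)(C)C(C)(C)C)c12 | intermediate
9 | 1,4-benzoquinone | O=C1C=CC(=O)C=C1 | starting material
10 | (4aR,5S,8R,8aR)-5-(tert-butyldimethylsilyloxy)-8-[8-methoxy-4-(pivaloyloxy)naphthalen-1-yl]-4a,5,8,8a-tetrahydronaphthalene-1,4-dione (all-cis endo adduct) | COc1cccc2c(OC(=O)C(C)(C)C)ccc([C@@H]3C=C[C@H](O[Si](C)(C)C(C)(C)C)[C@@H]4C(=O)C=CC(=O)[C@@H]43)c12 | intermediate
11 | (5S,8S)-8-(tert-butyldimethylsilyloxy)-5-[8-methoxy-4-(pivaloyloxy)naphthalen-1-yl]-5,8-dihydronaphthalene-1,4-diyl dipivalate (5,8-cis) | COc1cccc2c(OC(=O)C(C)(C)C)ccc([C@@H]3C=C[C@H](O[Si](C)(C)C(C)(C)C)c4c(OC(=O)C(C)(C)C)ccc(OC(=O)C(C)(C)C)c43)c12 | intermediate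
12 | (5S,8S)-8-(tert-butyldimethylsilyloxy)-5-[8-methoxy-4-(pivaloyloxy)naphthalen-1-yl]-5,6,7,8-tetrahydronaphthalene-1,4-diyl dipivalate (5,8-cis) | COc1cccc2c(OC(=O)C(C)(C)C)ccc([C@@H]3CC[C@H](O[Si](C)(C)C(C)(C)C)c4c(OC(=O)C(C)(C)C)ccc(OC(=O)C(C)(C)C)c43)c12 | intermediate
13 | (5S,8S)-8-hydroxy-5-[8-methoxy-4-(pivaloyloxy)naphthalen-1-yl]-5,6,7,8-tetrahydronaphthalene-1,4-diyl dipivalate (5,8-cis) | COc1cccc2c(OC(=O)C(C)(C)C)ccc([C@@H]3CC[C@H](O)c4c(OC(=O)C(C)(C)C)ccc(OC(=O)C(C)(C)C)c43)c12 | intermediate
14 | (5S)-5-[8-methoxy-4-(pivaloyloxy)naphthalen-1-yl]-8-oxo-5,6,7,8-tetrahydronaphthalene-1,4-diyl dipivalate | COc1cccc2c(OC(=O)C(C)(C)C)ccc([C@@H]3CCC(=O)c4c(OC(=O)C(C)(C)C)ccc(OC(=O)C(C)(C)C)c43)c12 | intermediate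
15 | (4S)-5,8-dihydroxy-4-(4-hydroxy-8-methoxynaphthalen-1-yl)-3,4-dihydronaphthalen-1(2H)-one | COc1cccc2c(O)ccc([C@@H]3CCC(=O)c4c(O)ccc(O)c43)c12 | target

Total step count: 9
Longest linear sequence: 9 steps (1 → 15)

Steps most likely to fail

1. Step 5. Facial, endo/exo or orientational selectivity may leak (each lowers the enantiomeric purity, because all three converge on the antipode after aromatisation), or the acidic catalyst may cleave the silyl dienol ether before cycloaddition. The fallback replaces asymmetric catalysis by resolution and sets out from 8 and 9. The cycloaddition is run without catalyst (toluene, 25–50 °C) and worked up with Et3N/DMAP/PivCl as before; this gives 11 together with its mirror image, the (5R,8R)-dihydronaphthalene dipivalate F2, formed through the (4aS,5R,8S,8aS)-adduct F1. Diimide reduction and HF·pyridine as in steps 6 and 7 carry the racemate through the (5R,8R)-silyl ether F3 to racemic alcohol, that is 13 together with the (5R,8R)-alcohol F4. A lipase (Candida antarctica lipase B, vinyl acetate, MTBE, 30–40 °C) should acetylate the (8R)-carbinol, as the empirical rule for secondary alcohols with an aryl group as the large substituent predicts, giving the (5R,8R)-acetate F5 and leaving the (5S,8S)-alcohol, which is separated by chromatography. The route is rejoined at 13.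

2. Step 6. Diimide transfer to the ring alkene, which is flanked by two substituted carbons, may be slow, and prolonged reaction may allow aromatisation by loss of silanol. The fallback sets out from 11 and avoids the reduction altogether: a cationic iridium catalyst, [Ir(cod)(PMePh2)2]PF6 pre-activated with H2 (THF, rt), isomerises the allylic silyl ether through the oxygen-bearing C–H to the silyl enol ether, (5S)-8-(tert-butyldimethylsilyloxy)-5-[8-methoxy-4-(pivaloyloxy)naphthalen-1-yl]-5,6-dihydronaphthalene-1,4-diyl dipivalate F6. HF·pyridine (THF, 0 °C) then hydrolyses the enol ether to the ketone. The route is rejoined at 14, and steps 7 and 8 are not needed.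

3. Step 1. The electrophile may attack ortho to the hydroxyl group or in the methoxy-bearing ring, and the bromonaphthol may be over-oxidised towards the quinone. The fallback sets out from 1 and replaces electrophilic substitution by coordination-directed metalation. TIPSCl/imidazole (DMF) gives the silyl ether, triisopropyl[(5-methoxynaphthalen-1-yl)oxy]silane F7. t-BuLi (cyclohexane, rt) should lithiate the position peri to the methoxy group, as known for 1-methoxynaphthalene, while the bulky silyloxy group does not direct, and BrCF2CF2Br gives the bromide, [(4-bromo-5-methoxynaphthalen-1-yl)oxy]triisopropylsilane F8. TBAF (THF, 0 °C) frees the naphthol, and the route is rejoined at 2, which is pivaloylated to 3 as in the second half of step 1.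

Further compounds
F1 | step 5 | (4aS,5R,8S,8aS)-5-(tert-butyldimethylsilyloxy)-8-[8-methoxy-4-(pivaloyloxy)naphthalen-1-yl]-4a,5,8,8a-tetrahydronaphthalene-1,4-dione (enantiomer of 10) | COc1cccc2c(OC(=O)C(C)(C)C)ccc([C@H]3C=C[C@@H](O[Si](C)(C)C(C)(C)C)[C@H]4C(=O)C=CC(=O)[C@H]43)c12
F2 | step 5 | (5R,8R)-8-(tert-butyldimethylsilyloxy)-5-[8-methoxy-4-(pivaloyloxy)naphthalen-1-yl]-5,8-dihydronaphthalene-1,4-diyl dipivalate (enantiomer of 11) | COc1cccc2c(OC(=O)C(C)(C)C)ccc([C@H]3C=C[C@@H](O[Si](C)(C)C(C)(C)C)c4c(OC(=O)C(C)(C)C)ccc(OC(=O)C(C)(C)C)c43)c12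
F3 | step 5 | (5R,8R)-8-(tert-butyldimethylsilyloxy)-5-[8-methoxy-4-(pivaloyloxy)naphthalen-1-yl]-5,6,7,8-tetrahydronaphthalene-1,4-diyl dipivalate (enantiomer of 12) | COc1cccc2c(OC(=O)C(C)(C)C)ccc([C@H]3CC[C@@H](O[Si](C)(C)C(C)(C)C)c4c(OC(=O)C(C)(C)C)ccc(OC(=O)C(C)(C)C)c43)c12
F4 | step 5 | (5R,8R)-8-hydroxy-5-[8-methoxy-4-(pivaloyloxy)naphthalen-1-yl]-5,6,7,8-tetrahydronaphthalene-1,4-diyl dipivalate (enantiomer of 13) | COc1cccc2c(OC(=O)C(C)(C)C)ccc([C@H]3CC[C@@H](O)c4c(OC(=O)C(C)(C)C)ccc(OC(=O)C(C)(C)C)c43)c12
F5 | step 5 | (5R,8R)-8-acetoxy-5-[8-methoxy-4-(pivaloyloxy)naphthalen-1-yl]-5,6,7,8-tetrahydronaphthalene-1,4-diyl dipivalate | COc1cccc2c(OC(=O)C(C)(C)C)ccc([C@H]3CC[C@@H](OC(C)=O)c4c(OC(=O)C(C)(C)C)ccc(OC(=O)C(C)(C)C)c43)c12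
F6 | step 6 | (5S)-8-(tert-butyldimethylsilyloxy)-5-[8-methoxy-4-(pivaloyloxy)naphthalen-1-yl]-5,6-dihydronaphthalene-1,4-diyl dipivalate | COc1cccc2c(OC(=O)C(C)(C)C)ccc([C@@H]3CC=C(O[Si](C)(C)C(C)(C)C)c4c(OC(=O)C(C)(C)C)ccc(OC(=O)C(C)(C)C)c43)c12
F7 | step 1 | triisopropyl[(5-methoxynaphthalen-1-yl)oxy]silane | COc1cccc2c(O[Si](C(C)C)(C(C)C)C(C)C)cccc12
F8 | step 1 | [(4-bromo-5-methoxynaphthalen-1-yl)oxy]triisopropylsilane | COc1cccc2c(O[Si](C(C)C)(C(C)C)C(C)C)ccc(Br)c12
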